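**Retrosynthetic overview**
- The isopropyl group is added last by radical C–H alkylation of the quinone; before that, the lactone bridge is closed by a photoenol (internal redox) lactonisation that also expels the chiral auxiliary.
- Rings B and C come from one benzannulation: Michael addition of a ring A silyl enol ether to 2-acetyl-5-methoxy-1,4-benzoquinone (made by oxidative dearomatisation of an acetylhydroquinone), then aldol condensation and aromatisation.
- Ring A and its quaternary stereocentre come from an auxiliary-controlled Birch reduction–methylation of an o-anisamide, which dearomatises a cheap benzoic acid derivative.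
- Ring order: ring A (from the anisole ring), ring C (brought in as the quinone), ring B (forged between them), lactone bridge last.

Assumption: with the (R)-2-(methoxymethyl)pyrrolidine amide, methyl iodide enters the potassium-chelated Birch enolate anti to the methoxymethyl arm and gives the (1S) quaternary centre; this sense follows a chelation model and is not a recalled literature result, and both antipodes of the auxiliary are sold.

Locants in tricyclic names follow phenanthrene numbering: C1 quaternary carbon, C4 benzylic CH, C5 and C8 quinone carbonyls, C6 OMe, C7 i-Pr, C9 OH.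

**Step 1**
Reactants: 1 2-methoxybenzoyl chloride; 2 (R)-2-(methoxymethyl)pyrrolidine
Product: 3 (R)-(2-methoxyphenyl)[2-(methoxymethyl)pyrrolidin-1-yl]methanone
Conditions: 2 M NaOH (aq), CH2Cl2, 0 °C → rt
Reagents that add atoms: none
Why: Schotten–Baumann N-acylation of the secondary amine by the acid chloride; no stereocentre is touched.

**Step 2**
Reactants: 3
Product: 5 [(1S)-2-methoxy-1-methylcyclohexa-2,5-dien-1-yl][(2R)-2-(methoxymethyl)pyrrolidin-1-yl]methanone, via potassium amide enolate 4 (not isolated)
Conditions: K (2.3 equiv), t-BuOH (1.0 equiv), NH3(l)/THF, −78 °C; piperylene; MeI, −78 °C → rt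
Reagents that add atoms: iodomethane, CI
Why: Asymmetric Birch reduction–alkylation (Schultz): two-electron reduction and para protonation break the aromaticity of the anisole ring and give enolate 4, and MeI alkylates it on the face anti to the methoxymethyl arm of the K-chelated auxiliary, setting the (1S) quaternary centre (dr ≥ 95:5 expected).

**Step 3**
Reactants: 5
Product: 7 [(1S)-1-methyl-2-oxocyclohexyl][(2R)-2-(methoxymethyl)pyrrolidin-1-yl]methanone, via enone 6 (not isolated)
Conditions: 1 M HCl, MeOH, rt; then H2 (1 atm), 10% Pd/C, rt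
Reagents that add atoms: water, O
Why: Acid hydrolysis of the methyl enol ether gives the non-conjugable β,γ-enone 6, and heterogeneous catalytic hydrogenation saturates its isolated cis-alkene; the quaternary centre has no α-hydrogen and cannot epimerise.

**Step 4**
Reactants: 7
Product: 8 [(1S)-1-methyl-2-(trimethylsilyloxy)cyclohex-2-en-1-yl][(2R)-2-(methoxymethyl)pyrrolidin-1-yl]methanone
Conditions: LiN(i-Pr)2, THF, −78 °C; Me3SiCl, −78 → 0 °C; used crude
Reagents that add atoms: chlorotrimethylsilane, C[Si](C)(C)Cl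
Why: Enolate O-silylation; enolisation can only occur toward C3 because the other α-carbon is quaternary, so a single regiodefined silyl enol ether forms.

**Step 5**
Reactants: 9 2-methoxybenzene-1,4-diol (methoxyhydroquinone)
Product: 10 1-(2,5-dihydroxy-4-methoxyphenyl)ethanone
Conditions: AcOH, BF3·OEt2, 90 °C; H2O work-up
Reagents that add atoms: acetic acid, CC(=O)O
Why: Nencki/Fries-type Friedel–Crafts C-acetylation promoted by BF3; acylation goes para to OMe and ortho to OH, the most activated and least hindered position.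

**Step 6**
Reactants: 8; 10
Product: 14 [(1S)-9-hydroxy-6-methoxy-1-methyl-5,8-dioxo-1,2,3,4,5,8-hexahydrophenanthren-1-yl][(2R)-2-(methoxymethyl)pyrrolidin-1-yl]methanone, via acetylquinone 11 (not isolated), via Michael adduct 12 (not isolated), via naphthalenetriol 13 (not isolated)
Conditions: Ag2O, MgSO4, CH2Cl2, rt (10 → 11), filter; add to 8, CH2Cl2, −78 → 0 °C; K2CO3 (20 mol %), MeOH, 50 °C, Ar; then air, rt
Reagents that add atoms: none
Why: Tandem Mukaiyama–Michael/aldol benzannulation: oxidative dearomatisation of 10 gives acylquinone 11, whose doubly activated C3 accepts the silyl enol ether (silyl transfer to the quinone oxygen suppresses redox exchange), then under base the acetyl methyl condenses onto the ring A ketone, tautomerisation aromatises ring B to 13, and air reoxidises ring C; the epimeric centre of 12 is erased on aromatisation and C1 is untouched.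

**Step 7**
Reactants: 14
Product: 18 (1S,4R)-9-hydroxy-6-methoxy-1-methyl-5,8-dioxo-1,2,3,4,5,8-hexahydrophenanthrene-1-carboxylic acid 1,4-lactone, via photoenol 15 (not isolated), via iminium ether 16 (not isolated), via hydroquinone lactone 17 (not isolated)
Conditions: hν (427 nm LEDs), degassed MeCN/NaOAc–AcOH buffer pH 5 (4:1), rt; then air
Reagents that add atoms: water, O
Why: Proposed new method: excitation of the quinone causes 1,5-hydrogen transfer from the ortho benzylic C4–H to the C5 carbonyl (photoenolisation of an o-alkyl aryl ketone, as established for 5-methyl-1,4-naphthoquinone), the quinone methide 15 is captured at C4 by the pseudo-axial amide oxygen, water hydrolyses iminium ether 16 to lactone 17 with release of the auxiliary, and air restores the quinone; the bridge can only close cis, so the (1S) centre fixes C4 as (R); the closest known reaction types are nucleophile trapping of photoenols and the amide-to-lactone transfer of Schultz iodolactonisations.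

**Step 8**
Reactants: 18
Product: 19 (1S,4R)-9-hydroxy-6-methoxy-1-methyl-7-(propan-2-yl)-5,8-dioxo-1,2,3,4,5,8-hexahydrophenanthrene-1-carboxylic acid 1,4-lactone (CNP0271770.1)
Conditions: i-PrCO2H, AgNO3 (20 mol %), (NH4)2S2O8, MeCN/H2O (1:1), 65 °C
Reagents that add atoms: 2-methylpropanoic acid, CC(C)C(=O)O
Why: Kochi–Anderson (Jacobsen–Torssell) decarboxylative radical alkylation; the nucleophilic isopropyl radical adds to C7, the only unsubstituted quinone carbon, and the adduct is reoxidised to the quinone without touching either stereocentre.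

**Compound list**
1 | 2-methoxybenzoyl chloride | COc1ccccc1C(Cl)=O | starting material
2 | (R)-2-(methoxymethyl)pyrrolidine | COC[C@H]1CCCN1 | starting material
3 | (R)-(2-methoxyphenyl)[2-(methoxymethyl)pyrrolidin-1-yl]methanone | COC[C@H]1CCCN1C(=O)c1ccccc1OC | intermediate
4 | potassium amide enolate of the 1,4-dihydro derivative of 3 | COC[C@H]1CCCN1C([O-])=C1C=CCC=C1OC.[K+] | intermediate
5 | [(1S)-2-methoxy-1-methylcyclohexa-2,5-dien-1-yl][(2R)-2-(methoxymethyl)pyrrolidin-1-yl]methanone | COC1=CCC=C[C@]1(C)C(=O)N1CCC[C@@H]1COC | intermediate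
6 | [(1S)-1-methyl-6-oxocyclohex-2-en-1-yl][(2R)-2-(methoxymethyl)pyrrolidin-1-yl]methanone | O=C1CCC=C[C@]1(C)C(=O)N1CCC[C@@H]1COC | intermediate
7 | [(1S)-1-methyl-2-oxocyclohexyl][(2R)-2-(methoxymethyl)pyrrolidin-1-yl]methanone | O=C1CCCC[C@]1(C)C(=O)N1CCC[C@@H]1COC | intermediate
8 | [(1S)-1-methyl-2-(trimethylsilyloxy)cyclohex-2-en-1-yl][(2R)-2-(methoxymethyl)pyrrolidin-1-yl]methanone | C[Si](C)(C)OC1=CCCC[C@]1(C)C(=O)N1CCC[C@@H]1COC | intermediate
9 | 2-methoxybenzene-1,4-diol | COc1cc(O)ccc1O | starting material
10 | 1-(2,5-dihydroxy-4-methoxyphenyl)ethanone | CC(=O)c1cc(O)c(OC)cc1O | intermediate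
11 | 2-acetyl-5-methoxy-1,4-benzoquinone | CC(=O)C1=CC(=O)C(OC)=CC1=O | intermediate
12 | [(1S)-3-(2-acetyl-3,6-dihydroxy-5-methoxyphenyl)-1-methyl-2-oxocyclohexyl][(2R)-2-(methoxymethyl)pyrrolidin-1-yl]methanone (C3 epimers, silyl group already lost to methanol) | CC(=O)c1c(O)cc(OC)c(O)c1C1CCC[C@](C)(C(=O)N2CCC[C@@H]2COC)C1=O | intermediate
13 | [(1S)-5,8,9-trihydroxy-6-methoxy-1-methyl-1,2,3,4-tetrahydrophenanthren-1-yl][(2R)-2-(methoxymethyl)pyrrolidin-1-yl]methanone | COc1cc(O)c2c(O)cc3c(c2c1O)CCC[C@]3(C)C(=O)N1CCC[C@@H]1COC | intermediate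
14 | [(1S)-9-hydroxy-6-methoxy-1-methyl-5,8-dioxo-1,2,3,4,5,8-hexahydrophenanthren-1-yl][(2R)-2-(methoxymethyl)pyrrolidin-1-yl]methanone | COC1=CC(=O)c2c(O)cc3c(c2C1=O)CCC[C@]3(C)C(=O)N1CCC[C@@H]1COC | intermediate
15 | photoenol of 14 (C5 enol, exocyclic C4=C4a quinone methide, C8 carbonyl kept) | COC1=CC(=O)C2=C(O)C=C3C(=CCC[C@]3(C)C(=O)N4CCC[C@@H]4COC)C2=C1O | intermediate
16 | iminium ether (inner salt) of the C4–O bridged hydroquinone, auxiliary still on the bridge carbon | COc1cc([O-])c2c(O)cc3c(c2c1O)[C@H]1CC[C@]3(C)C(=[N+]2CCC[C@@H]2COC)O1 | intermediate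
17 | (1S,4R)-5,8,9-trihydroxy-6-methoxy-1-methyl-1,2,3,4-tetrahydrophenanthrene-1-carboxylic acid 1,4-lactone | COc1cc(O)c2c(O)cc3c(c2c1O)[C@H]1CC[C@]3(C)C(=O)O1 | intermediate
18 | (1S,4R)-9-hydroxy-6-methoxy-1-methyl-5,8-dioxo-1,2,3,4,5,8-hexahydrophenanthrene-1-carboxylic acid 1,4-lactone | COC1=CC(=O)c2c(O)cc3c(c2C1=O)[C@H]1CC[C@]3(C)C(=O)O1 | intermediate
19 | (1S,4R)-9-hydroxy-6-methoxy-1-methyl-7-(propan-2-yl)-5,8-dioxo-1,2,3,4,5,8-hexahydrophenanthrene-1-carboxylic acid 1,4-lactone (CNP0271770.1) | COC1=C(C(C)C)C(=O)c2c(O)cc3c(c2C1=O)[C@H]1CC[C@]3(C)C(=O)O1 | target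

**Totals**
Total step count: 8. Longest linear sequence: 7 (steps 1, 2, 3, 4, 6, 7, 8).

**Steps most likely to fail, with fallbacks**

Step 6 (benzannulation). The risks are closure of the hydroquinone oxygen onto the ring A ketone to give a benzofuran, redox exchange between 11 and 12, and a slow aldol at the hindered ketone. The fallback sets out from 7 and 9 and comes back at 14. Horner–Wadsworth–Emmons olefination of 7 with trimethyl phosphonoacetate and NaH gives the exocyclic enoate F1. γ-Deprotonation with LiN(i-Pr)2 and O-silylation with Me3SiCl gives the vinylketene silyl acetal F2. Bromination of 9 with NBS and oxidation with Ag2O gives 2-bromo-5-methoxy-1,4-benzoquinone F3. A Brassard-type Diels–Alder reaction of F2 with F3 is regiospecific because the nucleophilic diene terminus attacks the unsubstituted carbon next to C–Br; loss of HBr and methanol and hydrolysis of the aryl silyl ether on work-up give 14.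

Step 7 (photoenol lactonisation). The risks are fast reketonisation of the photoenol, deactivation through the hydrogen-bonded peri hydroxyl, and capture by water leading to over-oxidation at C4. The fallback sets out from 14 and comes back at 18. Reductive methylation (Na2S2O4, then Me2SO4, K2CO3, acetone) gives the tetramethyl ether F4. DDQ in dry CH2Cl2 abstracts the benzylic hydride para to the C9 methoxy group, the amide oxygen closes the bridge, and added water hydrolyses the iminium ether to the tetramethoxy lactone F5. (NH4)2Ce(NO3)6 in MeCN/H2O unmasks the quinone to give the dimethoxyquinone F6. BCl3 at −78 °C cleaves the chelated peri methyl ether and gives 18.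

Step 8 (radical isopropylation). The risks are a modest yield, ipso attack at the methoxy-bearing carbon and oxidative damage to the phenol. The fallback sets out from 18 and comes back at 19. Electrophilic bromination (NBS, MeCN) at the enol-ether carbon C7 gives the 7-bromoquinone F7. Suzuki–Miyaura coupling with isopropenylboronic acid pinacol ester (Pd(PPh3)4, K2CO3, dioxane/H2O) gives the 7-isopropenylquinone F8. Homogeneous hydrogenation with RhCl(PPh3)3 and H2, which does not hydrogenolyse the benzylic lactone C–O bond, followed by air, gives 19.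

**Further compounds**
F1 | step 6 | methyl 2-{(2S)-2-methyl-2-[(2R)-2-(methoxymethyl)pyrrolidine-1-carbonyl]cyclohexylidene}acetate | COC(=O)C=C1CCCC[C@]1(C)C(=O)N1CCC[C@@H]1COC
F2 | step 6 | {(1S)-2-[2-methoxy-2-(trimethylsilyloxy)ethenyl]-1-methylcyclohex-2-en-1-yl}[(2R)-2-(methoxymethyl)pyrrolidin-1-yl]methanone | COC(O[Si](C)(C)C)=CC1=CCCC[C@]1(C)C(=O)N1CCC[C@@H]1COC
F3 | step 6 | 2-bromo-5-methoxy-1,4-benzoquinone | COC1=CC(=O)C(Br)=CC1=O
F4 | step 7 | [(1S)-5,6,8,9-tetramethoxy-1-methyl-1,2,3,4-tetrahydrophenanthren-1-yl][(2R)-2-(methoxymethyl)pyrrolidin-1-yl]methanone | COc1cc(OC)c2c(OC)cc3c(c2c1OC)CCC[C@]3(C)C(=O)N1CCC[C@@H]1COC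
F5 | step 7 | (1S,4R)-5,6,8,9-tetramethoxy-1-methyl-1,2,3,4-tetrahydrophenanthrene-1-carboxylic acid 1,4-lactone | COc1cc(OC)c2c(OC)cc3c(c2c1OC)[C@H]1CC[C@]3(C)C(=O)O1
F6 | step 7 | (1S,4R)-6,9-dimethoxy-1-methyl-5,8-dioxo-1,2,3,4,5,8-hexahydrophenanthrene-1-carboxylic acid 1,4-lactone | COC1=CC(=O)c2c(OC)cc3c(c2C1=O)[C@H]1CC[C@]3(C)C(=O)O1
F7 | step 8 | (1S,4R)-7-bromo-9-hydroxy-6-methoxy-1-methyl-5,8-dioxo-1,2,3,4,5,8-hexahydrophenanthrene-1-carboxylic acid 1,4-lactone | COC1=C(Br)C(=O)c2c(O)cc3c(c2C1=O)[C@H]1CC[C@]3(C)C(=O)O1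
F8 | step 8 | (1S,4R)-9-hydroxy-6-methoxy-1-methyl-5,8-dioxo-7-(prop-1-en-2-yl)-1,2,3,4,5,8-hexahydrophenanthrene-1-carboxylic acid 1,4-lactone | COC1=C(C(C)=C)C(=O)c2c(O)cc3c(c2C1=O)[C@H]1CC[C@]3(C)C(=O)O1
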